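**Assumption:** the [C@] centre in the SMILES decodes as (R), with priorities OH > aryl > CH2 > CH3. Compounds 1 (≥98% ee), 3, 7 and 10 are taken as commercial.

## Retrosynthetic overview
1. The ring-C phenol is removed first: C–OH ⇒ C–H, installed last by tertiary-alcohol-directed Ir C–H silylation and Tamao oxidation. Ring C becomes a symmetric p-phenylene, so its two ortho sites are equivalent.
2. The diarylmethane comes from a ring-B aldehyde tosylhydrazone and a ring-C boronic acid (metal-free diazo/boronate 1,2-shift). The CHO carbon of o-orsellinaldehyde fixes the ring-B regiochemistry.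
3. The (R)-carbinol comes from (S)-1-(4-chlorophenyl)ethyl carbamate and 4-methylpentyl-Bpin by stereospecific lithiation–borylation–oxidation. No ketone/RMgX addition is used.
4. The diaryl ether comes from Chan–Lam arylation of the non-chelated 4-OH of orsellinaldehyde.
5. Rings A, B and C are all bought (7, 10, 1). The only ring formed is a transient benzoxasilole, made in step 11 and opened in step 12.

## Route

**Step 1**
Reactants: 1, (S)-1-(4-chlorophenyl)ethanol
Product: 2, (S)-1-(4-chlorophenyl)ethyl N,N-diisopropylcarbamate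
Conditions: iPr2NCOCl, Et3N, CH2Cl2, reflux, 48 h
Reagents that add atoms: N,N-diisopropylcarbamoyl chloride, CC(C)N(C(C)C)C(Cl)=O
Why: O-carbamoylation (acyl substitution at oxygen) leaves the C–O bond of the stereocentre untouched, so (S) is retained.

**Step 2**
Reactants: 3, 4-methylpent-1-ene
Product: 4, 2-(4-methylpentyl)-4,4,5,5-tetramethyl-1,3,2-dioxaborolane
Conditions: HBpin, [Ir(cod)Cl]2 (1.5 mol %), dppm (3 mol %), CH2Cl2, rt
Reagents that add atoms: pinacolborane, [H]B1OC(C)(C)C(C)(C)O1
Why: Ir-catalysed anti-Markovnikov hydroboration of a terminal alkene gives the primary boronic ester only.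

**Step 3** (key step, sets the stereocentre)
Reactants: 2, carbamate; 4, 4-methylpentyl-Bpin
Product: 5, (R)-2-(4-chlorophenyl)-6-methylheptan-2-ol
Conditions: sBuLi, Et2O, −78 °C, 1 h; 4, −78 °C, 1 h; MgBr2/MeOH, −78 °C → rt; then NaOH, 30% H2O2, THF, 0 °C → rt
Reagents that add atoms: hydrogen peroxide, OO (supplies the carbinol O)
Why: In this lithiation–borylation, deprotonation and boronate formation go with retention, the anti-periplanar 1,2-metallate shift expels OCb with inversion, and C–B oxidation goes with retention, so the alkyl group takes the place of H and O the place of OCb, making (S)-2 into (R)-5 by CIP change; MgBr2/MeOH suppresses ate-complex reversal, and ArCl survives sBuLi at −78 °C.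

**Step 4**
Reactants: 5
Product: 6, (R)-[4-(2-hydroxy-6-methylheptan-2-yl)phenyl]boronic acid
Conditions: B2(OH)4, XPhos-Pd-G2 (2 mol %), XPhos, KOAc, EtOH, 80 °C
Reagents that add atoms: tetrahydroxydiboron, OB(O)B(O)O
Why: Miyaura-type Pd borylation of the aryl chloride gives the free boronic acid directly, and the weak base with no acid leaves the tertiary benzylic alcohol and its configuration intact.

**Step 5**
Reactants: 7, 3-bromo-5-methylphenol
Product: 8, (3-bromo-5-methylphenoxy)triisopropylsilane
Conditions: TIPSCl, imidazole, DMF, rt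
Reagents that add atoms: TIPSCl, CC(C)[Si](Cl)(C(C)C)C(C)C
Why: Standard phenol silylation; TIPS is chosen to survive nBuLi, Cu(II)/pyridine and hot K2CO3, and to leave with fluoride.

**Step 6**
Reactants: 8
Product: 9, [3-methyl-5-(triisopropylsilyloxy)phenyl]boronic acid
Conditions: nBuLi, THF, −78 °C; B(OiPr)3, −78 °C → rt; aq NH4Cl
Reagents that add atoms: triisopropyl borate, CC(C)OB(OC(C)C)OC(C)C; water, O
Why: Br–Li exchange followed by borate trapping and hydrolysis; the aryllithium sits meta to OSi, so no retro-Brook silyl migration is possible.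

**Step 7**
Reactants: 10, 2,4-dihydroxy-6-methylbenzaldehyde (o-orsellinaldehyde); 9 (2 equiv)
Product: 11, 2-hydroxy-6-methyl-4-[3-methyl-5-(triisopropylsilyloxy)phenoxy]benzaldehyde
Conditions: Cu(OAc)2 (1.5 equiv), pyridine, 4 Å MS, CH2Cl2, dry air, rt, 48 h
Reagents that add atoms: none
Why: Chan–Lam–Evans O-arylation, where the 4-OH is the more acidic and accessible site and the 2-OH is hydrogen-bonded to CHO, the same bias that makes 4-O-alkylation of resorcylaldehydes selective.

**Step 8**
Reactants: 11
Product: 12, 2-methyl-4-[3-methyl-5-(triisopropylsilyloxy)phenoxy]-6-(triisopropylsilyloxy)benzaldehyde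
Conditions: TIPSOTf, 2,6-lutidine, CH2Cl2, 0 °C → rt
Reagents that add atoms: TIPSOTf, CC(C)[Si](OS(=O)(=O)C(F)(F)F)(C(C)C)C(C)C
Why: The silyl triflate overcomes the chelated phenol, and capping it prevents O–H trapping of the diazo species in step 10.

**Step 9**
Reactants: 12
Product: 13, (E)-N′-tosylhydrazone of 12
Conditions: TsNHNH2, MeOH/THF, 50 °C
Reagents that add atoms: p-toluenesulfonyl hydrazide, Cc1ccc(cc1)S(=O)(=O)NN
Why: Simple carbonyl condensation that gives a crystalline hydrazone and leaves the silyl ethers unaffected.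

**Step 10** (key fragment union)
Reactants: 13; 6 (1.5 equiv)
Product: 14, (R)-6-methyl-2-[4-({2-methyl-4-[3-methyl-5-(TIPSO)phenoxy]-6-(TIPSO)phenyl}methyl)phenyl]heptan-2-ol
Conditions: K2CO3, 1,4-dioxane, 110 °C, 4–6 h
Reagents that add atoms: none (the TsNHNH2 residue is lost as N2 and Ts−)
Why: In this Barluenga–Valdés reductive coupling, Bamford–Stevens loss of sulfinate gives the aryldiazomethane, which adds to the boronic acid, undergoes 1,2-aryl shift with loss of N2, and the benzhydryl boronic acid protodeboronates in situ to CH2, while the hindered tertiary OH does not compete and the stereocentre is remote.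

**Step 11** (key late-stage C–H functionalisation)
Reactants: 14
Product: 15, (R)-1,1-diethyl-3-methyl-3-(4-methylpentyl)-6-({2-methyl-4-[3-methyl-5-(TIPSO)phenoxy]-6-(TIPSO)phenyl}methyl)-1,3-dihydrobenzo[c][1,2]oxasilole
Conditions: Et2SiH2, [Ir(cod)OMe]2 (0.5 mol %), THF, rt → 50 °C; evaporate; [Ir(cod)OMe]2 (2 mol %), 1,10-phenanthroline (4 mol %), norbornene, THF, 100 °C
Reagents that add atoms: diethylsilane, CC[SiH2]CC
Why: Hydroxyl-directed Ir-catalysed ortho C–H silylation (dehydrogenative O-silylation, then cyclisation of the hydridosilyl ether) can only reach the two equivalent ring-C ortho C–H bonds through a five-membered ring, with gem-disubstitution helping closure and no bond to the stereocentre being broken.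

**Step 12**
Reactants: 15
Product: 16, target, (R)-configured
Conditions: 30% H2O2, KHCO3, THF/MeOH 1:1, rt; aq Na2S2O3 quench; then TBAF (3 equiv), THF, 0 °C → rt (telescoped); pH 7 work-up, Et3N-deactivated silica
Reagents that add atoms: hydrogen peroxide, OO (supplies the ring-C phenol O)
Why: Tamao–Fleming oxidation of the activated aryl–Si(OR) bond gives the phenol and frees the tertiary alcohol, fluoride then removes both aryl TIPS ethers, and the base/neutral medium avoids ionisation or racemisation of the o-hydroxy tertiary benzylic alcohol.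

## Compound list
| No. | Name | SMILES | Role |
|---|---|---|---|
| 1 | (S)-1-(4-chlorophenyl)ethanol | C[C@H](O)c1ccc(Cl)cc1 | starting material |
| 2 | (S)-1-(4-chlorophenyl)ethyl N,N-diisopropylcarbamate | C[C@H](OC(=O)N(C(C)C)C(C)C)c1ccc(Cl)cc1 | intermediate |
| 3 | 4-methylpent-1-ene | C=CCC(C)C | starting material |
| 4 | 4-methylpentyl-Bpin | CC(C)CCCB1OC(C)(C)C(C)(C)O1 | intermediate |
| 5 | (R)-2-(4-chlorophenyl)-6-methylheptan-2-ol | CC(C)CCC[C@@](C)(O)c1ccc(Cl)cc1 | intermediate |
| 6 | (R)-[4-(2-hydroxy-6-methylheptan-2-yl)phenyl]boronic acid | CC(C)CCC[C@@](C)(O)c1ccc(B(O)O)cc1 | intermediate |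
| 7 | 3-bromo-5-methylphenol | Cc1cc(O)cc(Br)c1 | starting material |
| 8 | (3-bromo-5-methylphenoxy)triisopropylsilane | Cc1cc(Br)cc(O[Si](C(C)C)(C(C)C)C(C)C)c1 | intermediate |
| 9 | [3-methyl-5-(triisopropylsilyloxy)phenyl]boronic acid | Cc1cc(B(O)O)cc(O[Si](C(C)C)(C(C)C)C(C)C)c1 | intermediate |
| 10 | 2,4-dihydroxy-6-methylbenzaldehyde | Cc1cc(O)cc(O)c1C=O | starting material |
| 11 | 4-aryloxy-2-hydroxy-6-methylbenzaldehyde (ring A OTIPS) | Cc1cc(Oc2cc(C)cc(O[Si](C(C)C)(C(C)C)C(C)C)c2)cc(O)c1C=O | intermediate |
| 12 | bis-TIPS aldehyde | Cc1cc(Oc2cc(C)cc(O[Si](C(C)C)(C(C)C)C(C)C)c2)cc(O[Si](C(C)C)(C(C)C)C(C)C)c1C=O | intermediate |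
| 13 | (E)-N-tosylhydrazone of 12 | Cc1cc(Oc2cc(C)cc(O[Si](C(C)C)(C(C)C)C(C)C)c2)cc(O[Si](C(C)C)(C(C)C)C(C)C)c1/C=N/NS(=O)(=O)c1ccc(C)cc1 | intermediate |
| 14 | (R)-diarylmethane tertiary alcohol, bis-TIPS | CC(C)CCC[C@@](C)(O)c1ccc(Cc2c(C)cc(Oc3cc(C)cc(O[Si](C(C)C)(C(C)C)C(C)C)c3)cc2O[Si](C(C)C)(C(C)C)C(C)C)cc1 | intermediate |
| 15 | (R)-benzoxasilole | CC[Si]1(CC)O[C@](C)(CCCC(C)C)c2ccc(Cc3c(C)cc(Oc4cc(C)cc(O[Si](C(C)C)(C(C)C)C(C)C)c4)cc3O[Si](C(C)C)(C(C)C)C(C)C)cc21 | intermediate |
| 16 | CID46887020, (R) | Cc1cc(O)cc(Oc2cc(C)c(Cc3ccc([C@](C)(O)CCCC(C)C)c(O)c3)c(O)c2)c1 | target |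

## Totals and risks
**Total steps:** 12.
**Longest linear sequence:** 8 steps (7 → 8 → 9 → 11 → 12 → 13 → 14 → 15 → 16). The chiral branch is 6 steps.

**Steps most likely to fail:**
1. **Step 10.** The diazo carbon is flanked by two ortho substituents, and an aryl TIPS ether may be lost in hot K2CO3. Fallback: abandon the carbene route. Reduce 12 with NaBH4, form the benzylic methyl carbonate, and join it to 6 by Pd-catalysed benzylic sp3–sp2 Suzuki–Miyaura coupling.
2. **Step 7.** The salicylaldehyde motif can chelate Cu, and the electron-poor phenol may give low yield or some 2-O-arylation. Fallback: replace 10 with orsellinic acid acetonide (7-hydroxy-2,2,5-trimethyl-4H-1,3-benzodioxin-4-one), which has only one free OH. Form the ether by Ullmann coupling with 8, then open the dioxinone reductively and re-oxidise (LiAlH4, then MnO2) to reach 11.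
3. **Step 11.** O-silylation of the hindered tertiary alcohol and the C–H silylation are being asked of a large substrate. Fallback: give up late-stage C–H oxidation and carry the oxygen from the start. O-protect 4′-chloro-2′-hydroxyacetophenone, reduce it to the (S)-alcohol by Noyori transfer hydrogenation, then follow steps 1, 3, 4 and 10 as written.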